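**Retrosynthetic overview**
1. The C4–O bond on the phenol-bearing flavan is cut last: target 13 comes from ortho-quinone methide 12 (made from diol 8) and trans-flavan-4-ol 10 by oxa-Michael addition.
2. Both 8 and 10 come from one ketone, (S)-5,6,7-trimethoxyflavanone 6: 8 by peri-selective O-demethylation and reduction, 10 by reduction and C4 epimerisation.
3. Ketone 6 comes from chromone 4 and phenylboronic acid 5 by asymmetric 1,4-addition, which sets C2 in both halves.
4. Chromone 4 comes from 3,4,5-trimethoxyphenol 1 by ortho-acetylation and enaminone cyclisation.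
5. Ring order: benzo ring bought, pyranone ring closed in step 2, phenyl ring attached in step 3, the two flavan units joined in step 7.

Assumption: flavan numbering (O1, C2, C3, C4, C4a, C5–C8, C8a) is used throughout; diol 8 is drawn as its major cis epimer, and its C4 configuration does not matter because step 7 erases it.

Step 1
Reactants: 1 3,4,5-trimethoxyphenol
Product: 2 1-(6-hydroxy-2,3,4-trimethoxyphenyl)ethan-1-one
Conditions: AcOH (3 equiv), BF3·OEt2 (neat), 90 °C, 2 h; then aq. NaOAc, 23 °C
Reagents that add atoms: acetic acid (CC(=O)O)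
Why: Friedel–Crafts (Fries-type) C-acetylation of a strongly activated phenol can only go ortho to the hydroxyl, because the para position carries a methoxy group and the two ortho positions are equivalent; no stereocentre is formed.

Step 2
Reactants: 2 1-(6-hydroxy-2,3,4-trimethoxyphenyl)ethan-1-one
Product: 4 5,6,7-trimethoxy-4H-chromen-4-one, via enaminone 3 (not isolated)
Conditions: DMF-DMA (3 equiv), PhMe, 110 °C, 3 h; evaporate; then conc. HCl, CH2Cl2, 40 °C, 1 h
Reagents that add atoms: N,N-dimethylformamide dimethyl acetal (COC(OC)N(C)C)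
Why: Enaminone condensation at the acetyl methyl group followed by acid-mediated 6-endo addition of the phenol and loss of dimethylamine is the standard enaminone chromone synthesis; no stereocentre is formed.

Step 3
Reactants: 4 5,6,7-trimethoxy-4H-chromen-4-one; 5 phenylboronic acid
Product: 6 (2S)-5,6,7-trimethoxy-2-phenylchroman-4-one
Conditions: 5 (3 equiv), [Rh(OH)(cod)]2 (1.5 mol%), (S)-MeO-F12-BIPHEP [(S)-6,6'-dimethoxy-2,2'-bis{bis(3,4,5-trifluorophenyl)phosphino}biphenyl] (3.3 mol%), PhMe/H2O (10:1), 40 °C, 12 h; recrystallise
Reagents that add atoms: none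
Why: Hayashi–Miyaura rhodium-catalysed asymmetric 1,4-addition, in which the phenyl–rhodium species carrying the electron-poor (S)-biaryl bisphosphine inserts the chromone C2=C3 bond from one enantioface (the sense that gives (S)-3-arylcyclohexanones from cyclohexenone) and so sets C2 as S; the sense is confirmed by optical rotation before the material is carried on.

Step 4
Reactants: 6 (2S)-5,6,7-trimethoxy-2-phenylchroman-4-one
Product: 7 (2S)-5-hydroxy-6,7-dimethoxy-2-phenylchroman-4-one
Conditions: BCl3 (1.5 equiv), CH2Cl2, −78 → −10 °C, 1 h; then aq. NaHCO3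
Reagents that add atoms: none
Why: Chelation-directed Lewis-acid ether cleavage, in which BCl3 bound to the C4 carbonyl removes only the peri 5-O-methyl group through a six-membered chelate, and the low temperature keeps the pyranone ring closed so C2 stays S.

Step 5
Reactants: 7 (2S)-5-hydroxy-6,7-dimethoxy-2-phenylchroman-4-one
Product: 8 (2S,4S)-6,7-dimethoxy-2-phenylchromane-4,5-diol
Conditions: NaBH4 (2 equiv), THF/EtOH (1:1), 0 → 23 °C, 2 h; KH2PO4/K2HPO4 buffer (pH 7) work-up; used crude at once
Reagents that add atoms: none
Why: Borohydride 1,2-reduction of the aryl ketone by axial hydride delivery gives mainly the 2,4-cis diol, and the neutral work-up preserves this acid-labile salicyl-type alcohol.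

Step 6
Reactants: 6 (2S)-5,6,7-trimethoxy-2-phenylchroman-4-one
Product: 10 (2S,4R)-5,6,7-trimethoxy-2-phenylchroman-4-ol, via cis-flavan-4-ol 9 (not isolated)
Conditions: LiBH4 (1.5 equiv), THF, 0 → 23 °C; then THF/H2O (1:1, 0.02 M), 1 M HCl to pH 2.5, 30 °C, 6 h; NaHCO3; chromatography on Et3N-washed silica
Reagents that add atoms: water (O)
Why: Borohydride 1,2-reduction gives cis alcohol 9 by axial hydride delivery, and the acidic aqueous hold epimerises C4 by reversible SN1 ionisation (acid-catalysed benzylic alcohol epimerisation through the 2,4,6-trioxygenated benzylic cation); water is recaptured axially on the half-chair cation with 2-phenyl equatorial, and the equatorial 4-OH of 9 suffers peri strain against the 5-OMe, so the 2,4-trans (4R) alcohol is both the kinetic and the thermodynamic product while C2 is untouched.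

Step 7
Reactants: 8 (2S,4S)-6,7-dimethoxy-2-phenylchromane-4,5-diol; 10 (2S,4R)-5,6,7-trimethoxy-2-phenylchroman-4-ol
Product: 13 beilschmieflavonoid B, via cyclic arylboronate 11 (not isolated), via ortho-quinone methide 12 (not isolated)
Conditions: 3,4,5-F3C6H2B(OH)2 (15 mol%), 2,6-di-tert-butylpyridine (15 mol%), 4 Å MS, PhMe, 45 °C; 8 added over 4 h to 10 (1.5 equiv); excess 10 recovered
Reagents that add atoms: none
Why: Proposed new method: a boronic-acid-catalysed dehydrative oxa-Michael cross-etherification in which the arylboronic acid condenses only with the 1,3-related phenol/benzylic alcohol pair of 8 to give boronate 11, whose C4–O bond ionises (push from O1, the 7-OMe and the boron-bound O5) to the boron-associated ortho-quinone methide 12, and the B–O oxygen then acts as general base while the 4-OH of 10 adds to C4 along the axial trajectory of the half-chair (2-phenyl equatorial), giving the 2,4-trans (4R) ether, while C4 of 10 stays R because its C–O bond is never broken; mono-ol 10 cannot chelate boron and is not ionised in toluene, the ring-locked E geometry of 12 forbids the 1,5-hydrogen shift to a flavene, and reversibility through 12 lets any cis ether or homo-ether of 8 drain to the peri-strain-free trans cross-ether as water is removed; the closest known reaction types are the stoichiometric phenylboronic-acid-templated generation of ortho-quinone methides from 4H-1,3,2-benzodioxaborinines, arylboronic-acid-catalysed dehydrative substitution of benzylic alcohols, and oxa-Michael addition of simple alcohols to ortho-quinone methides.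

**Compound list**
1 | 3,4,5-trimethoxyphenol | COc1cc(O)cc(OC)c1OC | starting material
2 | 1-(6-hydroxy-2,3,4-trimethoxyphenyl)ethan-1-one | CC(=O)c1c(O)cc(OC)c(OC)c1OC | intermediate
3 | (E)-3-(dimethylamino)-1-(6-hydroxy-2,3,4-trimethoxyphenyl)prop-2-en-1-one (enaminone) | CN(C)/C=C/C(=O)c1c(O)cc(OC)c(OC)c1OC | intermediate
4 | 5,6,7-trimethoxy-4H-chromen-4-one | COc1cc2occc(=O)c2c(OC)c1OC | intermediate
5 | phenylboronic acid | OB(O)c1ccccc1 | starting material
6 | (2S)-5,6,7-trimethoxy-2-phenylchroman-4-one [(S)-5,6,7-trimethoxyflavanone] | COc1cc2c(c(OC)c1OC)C(=O)C[C@@H](c1ccccc1)O2 | intermediate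
7 | (2S)-5-hydroxy-6,7-dimethoxy-2-phenylchroman-4-one | COc1cc2c(c(O)c1OC)C(=O)C[C@@H](c1ccccc1)O2 | intermediate
8 | (2S,4S)-6,7-dimethoxy-2-phenylchromane-4,5-diol (2,4-cis, major epimer) | COc1cc2c(c(O)c1OC)[C@@H](O)C[C@@H](c1ccccc1)O2 | intermediate
9 | (2S,4S)-5,6,7-trimethoxy-2-phenylchroman-4-ol (2,4-cis) | COc1cc2c(c(OC)c1OC)[C@@H](O)C[C@@H](c1ccccc1)O2 | intermediate
10 | (2S,4R)-5,6,7-trimethoxy-2-phenylchroman-4-ol (2,4-trans) | COc1cc2c(c(OC)c1OC)[C@H](O)C[C@@H](c1ccccc1)O2 | intermediate
11 | cyclic 3,4,5-trifluorophenylboronate of 8 (boron bridging O4 and O5, peri-fused 1,3,2-dioxaborinine) | COc1cc2c3c(c1OC)OB(c1cc(F)c(F)c(F)c1)O[C@H]3C[C@@H](c1ccccc1)O2 | intermediate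
12 | (2S)-6,7-dimethoxy-2-phenyl-2,3-dihydro-5H-chromen-5-one (ortho-quinone methide, C4=C4a, C5=O; formed as its O5–boron adduct) | COC1=C(OC)C(=O)C2=CC[C@@H](c3ccccc3)OC2=C1 | intermediate
13 | beilschmieflavonoid B, (2S,4R)-6,7-dimethoxy-2-phenyl-4-{[(2S,4R)-5,6,7-trimethoxy-2-phenylchroman-4-yl]oxy}chroman-5-ol | COc1cc2c(c(O)c1OC)[C@H](O[C@@H]1C[C@@H](c3ccccc3)Oc3cc(OC)c(OC)c(OC)c31)C[C@@H](c1ccccc1)O2 | target

**Step count**
Total steps: 7. Longest linear sequence: 6 (steps 1, 2, 3, 4, 5, 7); step 6 is the side branch from 6.

**Three steps most likely to fail**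

Step 7 (the proposed new etherification). Risks are slow ionisation of boronate 11, C-alkylation of the electron-rich C8 position of 10 by 12, and homo-ether formation from 8. The fallback uses known sulfone chemistry; it sets out from 8 and comes back at 13. Diol 8 is stirred with p-toluenesulfinic acid in CH2Cl2 at 23 °C, which gives (2S,4R)-6,7-dimethoxy-2-phenyl-4-(4-methylbenzenesulfonyl)chroman-5-ol F3 (its C4 configuration is irrelevant). F3 is then added at −40 → 0 °C to the sodium alkoxide of 10 (10 1.3 equiv, NaH 2.2 equiv, THF). Deprotonation of the phenol triggers 1,4-elimination of sulfinate to 12, which the alkoxide of 10 captures axially to give 13 after a buffered quench. This is the established base-induced ortho-quinone methide generation from 2-(sulfonylalkyl)phenols followed by oxa-Michael addition, run under fully non-acidic conditions.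

Step 6 (one-pot reduction and C4 epimerisation). Risks are a modest trans:cis equilibrium ratio and loss to flavene or bis-ether by-products. The fallback replaces thermodynamic SN1 equilibration by SN2 inversion; it sets out from 6 and comes back at 10. Ketone 6 is reduced with NaBH4 (MeOH/THF, 0 °C) and cis alcohol 9 is isolated. Mitsunobu reaction of 9 with benzoic acid (PPh3, DIAD, THF, 0 °C) gives (2S,4R)-5,6,7-trimethoxy-2-phenylchroman-4-yl benzoate F2 with inversion at C4. The benzoyl group is then removed by acyl reduction with i-Bu2AlH (CH2Cl2, −78 °C), which leaves the C4–O bond intact and gives 10.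

Step 4 (peri-demethylation of the chiral flavanone). Risks are Lewis-acid ring opening to the chalcone, which would erode C2, and a second demethylation at O6. The fallback demethylates before the stereocentre exists; it sets out from 4 and comes back at 7. Chromone 4 is treated with BCl3 (CH2Cl2, −78 → 0 °C) to give 5-hydroxy-6,7-dimethoxy-4H-chromen-4-one F1. F1 then undergoes the rhodium-catalysed asymmetric 1,4-addition of 5 under the step 3 conditions to give 7 directly; ketone 6 for step 6 still comes from step 3.

**Further compounds**
F1 | step 4 | 5-hydroxy-6,7-dimethoxy-4H-chromen-4-one | COc1cc2occc(=O)c2c(O)c1OC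
F2 | step 6 | (2S,4R)-5,6,7-trimethoxy-2-phenylchroman-4-yl benzoate | COc1cc2c(c(OC)c1OC)[C@H](OC(=O)c1ccccc1)C[C@@H](c1ccccc1)O2
F3 | step 7 | (2S,4R)-6,7-dimethoxy-2-phenyl-4-(4-methylbenzenesulfonyl)chroman-5-ol | COc1cc2c(c(O)c1OC)[C@H](S(=O)(=O)c1ccc(C)cc1)C[C@@H](c1ccccc1)O2
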